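**Assumption:** the sense of induction in the titanium/Schiff-base bromochlorination (step 1) is set by the ligand enantiomer; the enantiomer that gives (2R,3S)-2 is used.

**Retrosynthetic overview**
1. Target ⇐ one-pot hydrolysis of its methyl ester / aryl acetate.
2. Ring B, then ring A, form in one cationic cascade from an acyclic C20–aryl precursor: enantiopure vicinal bromochloride → bromiranium ion → E-trisubstituted olefin → (Z)-allylsilane. All five stereocentres follow from the one preset C–Br centre; desilylation gives the exocyclic methylene.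
3. Acyclic precursor ⇐ terminal alkyne + Me3SiCH2Cu + benzylic bromide (three-component carbocupration).
4. Alkyne ⇐ allylbarium from a C8 enyne allyl chloride + triflate of an enantioselectively bromochlorinated terpene alcohol.
5. Building blocks: a C10 terpene allylic alcohol, a C5 alkynol and a cresol-type benzoate.

**Route**

Step 1
Reactants: 1 geraniol
Product: 2 (2R,3S)-2-bromo-3-chloro-3,7-dimethyloct-6-en-1-ol
Conditions: NBS, ClTi(OiPr)3, chiral salicylaldimine amino-alcohol (Schiff-base) ligand (20 mol %), hexanes, −20 °C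
Reagents that add atoms: N-bromosuccinimide, O=C1CCC(=O)N1Br; chlorotitanium triisopropoxide, CC(C)O[Ti](Cl)(OC(C)C)OC(C)C
Why: Titanium-alkoxide-directed, ligand-controlled enantioselective bromochlorination of an allylic alcohol: the bound alkoxide confines reaction to the C2=C3 olefin, Br and Cl add anti with chloride at the tertiary C3 (Markovnikov), and the ligand fixes C2 as R and C3 as S.

Step 2
Reactants: 2 (2R,3S)-2-bromo-3-chloro-3,7-dimethyloct-6-en-1-ol
Product: 3 (2R,3S)-2-bromo-3-chloro-3,7-dimethyloct-6-en-1-yl trifluoromethanesulfonate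
Conditions: Tf2O, 2,6-lutidine, CH2Cl2, −78 °C (used at once)
Reagents that add atoms: trifluoromethanesulfonic anhydride, O=S(=O)(OS(=O)(=O)C(F)(F)F)C(F)(F)F
Why: Low-temperature O-sulfonylation (triflation) of a primary alcohol with a hindered base does not touch either stereocentre.

Step 3
Reactants: 4 pent-4-yn-1-ol
Product: 6 5-(trimethylsilyl)pent-4-yn-1-ol, via bis-silyl ether 5 (not isolated)
Conditions: n-BuLi (2.1 equiv), THF, −78 °C; Me3SiCl (2.2 equiv), −78 °C to rt; then 1 M HCl
Reagents that add atoms: chlorotrimethylsilane, C[Si](C)(C)Cl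
Why: Double deprotonation and bis-silylation followed by selective acidic cleavage of the labile O–Si bond (acetylide C-silylation) masks the acidic alkyne hydrogen for the organobarium step.

Step 4
Reactants: 6 5-(trimethylsilyl)pent-4-yn-1-ol
Product: 8 ethyl (2E)-2-methyl-7-(trimethylsilyl)hept-2-en-6-ynoate, via aldehyde 7 (not isolated)
Conditions: PhI(OAc)2, TEMPO (10 mol %), CH2Cl2, rt; then Ph3P=C(Me)CO2Et, rt
Reagents that add atoms: ethyl 2-(triphenylphosphoranylidene)propanoate, CCOC(=O)C(C)=P(c1ccccc1)(c1ccccc1)c1ccccc1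
Why: Oxoammonium oxidation to the aldehyde and in-pot Wittig olefination with a stabilised α-methyl ylide give the E-trisubstituted enoate (typically >95:5).

Step 5
Reactants: 8 ethyl (2E)-2-methyl-7-(trimethylsilyl)hept-2-en-6-ynoate
Product: 9 (2E)-2-methyl-7-(trimethylsilyl)hept-2-en-6-yn-1-ol
Conditions: iBu2AlH (2.2 equiv), CH2Cl2, −78 °C
Reagents that add atoms: none
Why: 1,2-Hydride reduction of the enoate by the aluminium hydride leaves the silyl alkyne and the olefin geometry intact.

Step 6
Reactants: 9 (2E)-2-methyl-7-(trimethylsilyl)hept-2-en-6-yn-1-ol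
Product: 10 [(5E)-7-chloro-6-methylhept-5-en-1-yn-1-yl]trimethylsilane
Conditions: NCS, Me2S, CH2Cl2, −20 to 0 °C
Reagents that add atoms: N-chlorosuccinimide, O=C1CCC(=O)N1Cl
Why: Corey–Kim chlorination (SN2 displacement of the alkoxysulfonium by chloride) converts the primary allylic alcohol to the chloride without allylic transposition or E/Z erosion.

Step 7
Reactants: 10 [(5E)-7-chloro-6-methylhept-5-en-1-yn-1-yl]trimethylsilane; 3 (2R,3S)-2-bromo-3-chloro-3,7-dimethyloct-6-en-1-yl trifluoromethanesulfonate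
Product: 12 [(5E,9R,10S)-9-bromo-10-chloro-6,10,14-trimethylpentadeca-5,13-dien-1-yn-1-yl]trimethylsilane, via allylbarium chloride 11 (not isolated)
Conditions: BaI2, lithium biphenylide (2 equiv), THF, rt; then 10, −78 °C; then 3, −78 °C
Reagents that add atoms: none
Why: Proposed new method: insertion of active barium into the allylic C–Cl bond at −78 °C gives a configurationally stable σ-allylbarium that reacts at its α-carbon, so SN2 displacement of the primary triflate (far faster at −78 °C than attack on the secondary bromide or tertiary chloride) should give the linear product with the E olefin and both halogen-bearing stereocentres intact; the closest known reaction type is the α-selective, geometry-retaining coupling of allylbarium reagents with allylic halides and carbonyl compounds.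

Step 8
Reactants: 12 [(5E,9R,10S)-9-bromo-10-chloro-6,10,14-trimethylpentadeca-5,13-dien-1-yn-1-yl]trimethylsilane
Product: 13 (5E,9R,10S)-9-bromo-10-chloro-6,10,14-trimethylpentadeca-5,13-dien-1-yne
Conditions: K2CO3 (0.2 equiv), MeOH, 0 °C
Reagents that add atoms: none
Why: Carbonate-catalysed methanolysis of the alkynyl C–Si bond (protodesilylation) is mild enough at 0 °C to leave the tertiary chloride / secondary bromide pair untouched.

Step 9
Reactants: 14 methyl 4-hydroxy-3-methylbenzoate
Product: 15 methyl 3-bromo-4-hydroxy-5-methylbenzoate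
Conditions: NBS, MeCN, 0 °C to rt
Reagents that add atoms: N-bromosuccinimide, O=C1CCC(=O)N1Br
Why: Electrophilic aromatic bromination occurs at the only free position ortho to the phenol (para blocked by the ester).

Step 10
Reactants: 15 methyl 3-bromo-4-hydroxy-5-methylbenzoate
Product: 16 methyl 4-(acetyloxy)-3-bromo-5-methylbenzoate
Conditions: Ac2O, pyridine, DMAP (cat.), CH2Cl2, rt
Reagents that add atoms: acetic anhydride, CC(=O)OC(C)=O
Why: DMAP-catalysed O-acetylation deactivates the ring and the phenolic oxygen for the radical bromination and, later, for the cationic cascade.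

Step 11
Reactants: 16 methyl 4-(acetyloxy)-3-bromo-5-methylbenzoate
Product: 17 methyl 4-(acetyloxy)-3-bromo-5-(bromomethyl)benzoate
Conditions: NBS, AIBN (cat.), PhCF3, 85 °C
Reagents that add atoms: N-bromosuccinimide, O=C1CCC(=O)N1Br
Why: Wohl–Ziegler radical bromination attacks the single benzylic methyl, and the electron-poor acetylated ring suppresses nuclear bromination.

Step 12
Reactants: 13 (5E,9R,10S)-9-bromo-10-chloro-6,10,14-trimethylpentadeca-5,13-dien-1-yne; 17 methyl 4-(acetyloxy)-3-bromo-5-(bromomethyl)benzoate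
Product: 19 methyl 4-(acetyloxy)-3-bromo-5-{(2Z,6E,10R,11S)-10-bromo-11-chloro-7,11,15-trimethyl-3-[(trimethylsilyl)methyl]hexadeca-2,6,14-trien-1-yl}benzoate, via alkenylcopper 18 (not isolated)
Conditions: Me3SiCH2MgCl, CuBr·SMe2, Et2O/Me2S, −40 to 20 °C; then 17, DMPU, P(OEt)3, −30 °C to rt
Reagents that add atoms: (trimethylsilyl)methylmagnesium chloride, C[Si](C)(C)C[Mg]Cl
Why: Normant carbocupration adds Me3SiCH2–Cu syn across the terminal alkyne with the silylmethyl group on the internal carbon, and alkylation of the alkenylcopper by the benzylic bromide with retention places CH2SiMe3 and CH2Ar cis (2Z) without touching the 6E olefin or the stereocentres.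

Step 13
Reactants: 19 methyl 4-(acetyloxy)-3-bromo-5-{(2Z,6E,10R,11S)-10-bromo-11-chloro-7,11,15-trimethyl-3-[(trimethylsilyl)methyl]hexadeca-2,6,14-trien-1-yl}benzoate
Product: 21 methyl 4-(acetyloxy)-3-bromo-5-{[(1R,4aS,5R,6R,8aS)-6-bromo-5,8a-dimethyl-2-methylidene-5-(4-methylpent-3-en-1-yl)decahydronaphthalen-1-yl]methyl}benzoate, via bromiranium chloride 20 (not isolated)
Conditions: (CF3)2CHOH (0.005 M), 2,6-di-tert-butyl-4-methylpyridine (1.5 equiv), 0 °C to rt
Reagents that add atoms: none
Why: Enantiospecific solvolytic bromonium-initiated polyene cyclisation with Sakurai-type allylsilane termination: ionisation of the tertiary chloride with anti participation of bromine gives the enantiopure bromiranium ion, which is opened anti at C11 by the 6E olefin and relayed through a chair–chair transition state to the 2Z allylsilane, so C10 keeps its configuration (C6 of 21, R, equatorial Br), C5, C4a, C8a and C1 are set relative to it (trans fusion, equatorial CH2Ar), and loss of the silyl group places the olefin exocyclic.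

Step 14
Reactants: 21 methyl 4-(acetyloxy)-3-bromo-5-{[(1R,4aS,5R,6R,8aS)-6-bromo-5,8a-dimethyl-2-methylidene-5-(4-methylpent-3-en-1-yl)decahydronaphthalen-1-yl]methyl}benzoate
Product: 22 callophycoic acid H, 3-bromo-5-{[(1R,4aS,5R,6R,8aS)-6-bromo-5,8a-dimethyl-2-methylidene-5-(4-methylpent-3-en-1-yl)decahydronaphthalen-1-yl]methyl}-4-hydroxybenzoic acid
Conditions: LiOH·H2O, THF/MeOH/H2O, rt to 40 °C; then 1 M HCl to pH 4 at 0 °C
Reagents that add atoms: lithium hydroxide, [Li+].[OH-]
Why: Saponification (acyl–oxygen cleavage) removes the aryl acetate and the methyl ester together, while the equatorial neopentyl-type secondary bromide has no antiperiplanar β-hydrogen and is shielded from SN2, so it and all stereocentres survive.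

**Compound list**
1 | geraniol, (2E)-3,7-dimethylocta-2,6-dien-1-ol | CC(C)=CCC/C(C)=C/CO | starting material
2 | (2R,3S)-2-bromo-3-chloro-3,7-dimethyloct-6-en-1-ol | OC[C@@H](Br)[C@@](C)(Cl)CCC=C(C)C | intermediate
3 | (2R,3S)-2-bromo-3-chloro-3,7-dimethyloct-6-en-1-yl trifluoromethanesulfonate | O=S(=O)(OC[C@@H](Br)[C@@](C)(Cl)CCC=C(C)C)C(F)(F)F | intermediate
4 | pent-4-yn-1-ol | C#CCCCO | starting material
5 | trimethyl{[5-(trimethylsilyl)pent-4-yn-1-yl]oxy}silane (not isolated) | C[Si](C)(C)C#CCCCO[Si](C)(C)C | intermediate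
6 | 5-(trimethylsilyl)pent-4-yn-1-ol | C[Si](C)(C)C#CCCCO | intermediate
7 | 5-(trimethylsilyl)pent-4-ynal (not isolated) | C[Si](C)(C)C#CCCC=O | intermediate
8 | ethyl (2E)-2-methyl-7-(trimethylsilyl)hept-2-en-6-ynoate | CCOC(=O)/C(C)=C/CCC#C[Si](C)(C)C | intermediate
9 | (2E)-2-methyl-7-(trimethylsilyl)hept-2-en-6-yn-1-ol | OC/C(C)=C/CCC#C[Si](C)(C)C | intermediate
10 | [(5E)-7-chloro-6-methylhept-5-en-1-yn-1-yl]trimethylsilane | ClC/C(C)=C/CCC#C[Si](C)(C)C | intermediate
11 | chlorido[(2E)-2-methyl-7-(trimethylsilyl)hept-2-en-6-yn-1-yl]barium (not isolated) | Cl[Ba]C/C(C)=C/CCC#C[Si](C)(C)C | intermediate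
12 | [(5E,9R,10S)-9-bromo-10-chloro-6,10,14-trimethylpentadeca-5,13-dien-1-yn-1-yl]trimethylsilane | C[Si](C)(C)C#CCC/C=C(\C)CC[C@@H](Br)[C@@](C)(Cl)CCC=C(C)C | intermediate
13 | (5E,9R,10S)-9-bromo-10-chloro-6,10,14-trimethylpentadeca-5,13-dien-1-yne | C#CCC/C=C(\C)CC[C@@H](Br)[C@@](C)(Cl)CCC=C(C)C | intermediate
14 | methyl 4-hydroxy-3-methylbenzoate | COC(=O)c1ccc(O)c(C)c1 | starting material
15 | methyl 3-bromo-4-hydroxy-5-methylbenzoate | COC(=O)c1cc(C)c(O)c(Br)c1 | intermediate
16 | methyl 4-(acetyloxy)-3-bromo-5-methylbenzoate | COC(=O)c1cc(C)c(OC(C)=O)c(Br)c1 | intermediate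
17 | methyl 4-(acetyloxy)-3-bromo-5-(bromomethyl)benzoate | COC(=O)c1cc(CBr)c(OC(C)=O)c(Br)c1 | intermediate
18 | {(1Z,5E,9R,10S)-9-bromo-10-chloro-6,10,14-trimethyl-2-[(trimethylsilyl)methyl]pentadeca-1,5,13-trien-1-yl}copper (not isolated) | [Cu]/C=C(\C[Si](C)(C)C)CC/C=C(\C)CC[C@@H](Br)[C@@](C)(Cl)CCC=C(C)C | intermediate
19 | methyl 4-(acetyloxy)-3-bromo-5-{(2Z,6E,10R,11S)-10-bromo-11-chloro-7,11,15-trimethyl-3-[(trimethylsilyl)methyl]hexadeca-2,6,14-trien-1-yl}benzoate | COC(=O)c1cc(Br)c(OC(C)=O)c(C/C=C(\C[Si](C)(C)C)CC/C=C(\C)CC[C@@H](Br)[C@@](C)(Cl)CCC=C(C)C)c1 | intermediate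
20 | bromiranium chloride ion pair from 19 (Br bridges side-chain C10 and C11; C10 unchanged, C11 inverted; not isolated) | COC(=O)c1cc(Br)c(OC(C)=O)c(C/C=C(\C[Si](C)(C)C)CC/C=C(\C)CC[C@H]2[Br+][C@]2(C)CCC=C(C)C)c1.[Cl-] | intermediate
21 | methyl 4-(acetyloxy)-3-bromo-5-{[(1R,4aS,5R,6R,8aS)-6-bromo-5,8a-dimethyl-2-methylidene-5-(4-methylpent-3-en-1-yl)decahydronaphthalen-1-yl]methyl}benzoate | C=C1CC[C@@H]2[C@@](C)(CCC=C(C)C)[C@H](Br)CC[C@@]2(C)[C@@H]1Cc1cc(C(=O)OC)cc(Br)c1OC(C)=O | intermediate
22 | callophycoic acid H | C=C1CC[C@@H]2[C@@](C)(CCC=C(C)C)[C@H](Br)CC[C@@]2(C)[C@@H]1Cc1cc(C(=O)O)cc(Br)c1O | target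

**Totals**
Total steps: 14. Longest linear sequence: 9 steps (3, 4, 5, 6, 7, 8, 12, 13, 14, from pent-4-yn-1-ol).

**Steps most likely to fail**

Step 7 (allylbarium + bromochloro triflate). The organobarium may attack the vicinal dihalide (elimination or halogen attack) or couple with imperfect α/E fidelity. The fallback keeps the halogens out until the carbon chain is joined and uses a sulfone instead of an allylmetal; it sets out from 10 and 1 and returns at 12. Chloride 10 is converted with PhSO2Na in DMF into the allylic sulfone trimethyl[(5E)-6-methyl-7-(phenylsulfonyl)hept-5-en-1-yn-1-yl]silane F1. Geraniol 1 is epoxidised under Sharpless conditions (Ti(OiPr)4, L-(+)-diethyl tartrate, t-BuOOH) to (2S,3S)-2,3-epoxygeraniol F2, which is triflated to the epoxy triflate F3. Lithiated F1 is alkylated by F3 (Biellmann-type α-alkylation, olefin geometry untouched) to the epoxy sulfone F4. The sulfone is removed with PdCl2(dppp)/LiBHEt3 to give the epoxy enyne F5. Li2NiBr4 opens the epoxide at its secondary carbon with inversion to the bromohydrin F6. Dry HCl in Et2O at −40 °C then exchanges the tertiary hydroxyl for chloride through the bromiranium ion (double inversion, net retention) to give 12.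

Step 12 (carbocupration and benzylation). Long exposure of the bromochloride to organocopper and a sluggish alkylation by the ortho-substituted, electron-poor benzylic bromide are the concerns. The fallback replaces the direct alkylation by a cross-coupling; it sets out from 13 (as its alkenylcopper 18) and 17 and returns at 19. Alkenylcopper 18 is quenched cold with iodine to the vinyl iodide {[(1Z,5E,9R,10S)-9-bromo-10-chloro-1-iodo-6,10,14-trimethylpentadeca-1,5,13-trien-2-yl]methyl}trimethylsilane F7. Bromide 17 is converted with zinc dust/LiCl into the benzylzinc bromide F8. A Pd(PPh3)4-catalysed Negishi coupling of F7 with F8 (retention at the olefin, vinyl iodide reacting before the aryl bromide) gives 19.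

Step 13 (one-operation bicyclisation). The cascade may stop after ring B, or the bromiranium ion may be diverted by solvent capture or elimination. The fallback closes the rings one at a time; it sets out from 19 and returns at 21. Compound 19 is ionised with a mild chloride-returning Lewis acid (ZnCl2, CH2Cl2, −40 °C) so that ring B closes and the tertiary cation is recaptured by chloride, giving the monocyclic tertiary chloride methyl 4-(acetyloxy)-3-bromo-5-{(2Z)-5-[(1R,2R,3R)-3-bromo-6-chloro-2,6-dimethyl-2-(4-methylpent-3-en-1-yl)cyclohexyl]-3-[(trimethylsilyl)methyl]pent-2-en-1-yl}benzoate F9. Ring A is then closed separately by an intramolecular Sakurai alkylation (SnCl4, CH2Cl2, −78 °C), the re-formed tertiary cation being attacked by the allylsilane through the chair with the side chain equatorial, to give 21.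

**Further compounds**
F1 | step 7 | trimethyl[(5E)-6-methyl-7-(phenylsulfonyl)hept-5-en-1-yn-1-yl]silane | O=S(=O)(C/C(C)=C/CCC#C[Si](C)(C)C)c1ccccc1
F2 | step 7 | (2S,3S)-2,3-epoxygeraniol, [(2S,3S)-3-methyl-3-(4-methylpent-3-en-1-yl)oxiran-2-yl]methanol | OC[C@@H]1O[C@@]1(C)CCC=C(C)C
F3 | step 7 | [(2S,3S)-3-methyl-3-(4-methylpent-3-en-1-yl)oxiran-2-yl]methyl trifluoromethanesulfonate | O=S(=O)(OC[C@@H]1O[C@@]1(C)CCC=C(C)C)C(F)(F)F
F4 | step 7 | trimethyl{(5E)-6-methyl-8-[(2S,3S)-3-methyl-3-(4-methylpent-3-en-1-yl)oxiran-2-yl]-7-(phenylsulfonyl)oct-5-en-1-yn-1-yl}silane (both C7 epimers) | C[Si](C)(C)C#CCC/C=C(\C)C(C[C@@H]1O[C@@]1(C)CCC=C(C)C)S(=O)(=O)c1ccccc1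
F5 | step 7 | trimethyl{(5E)-6-methyl-8-[(2S,3S)-3-methyl-3-(4-methylpent-3-en-1-yl)oxiran-2-yl]oct-5-en-1-yn-1-yl}silane | C[Si](C)(C)C#CCC/C=C(\C)CC[C@@H]1O[C@@]1(C)CCC=C(C)C
F6 | step 7 | (5E,9R,10S)-9-bromo-6,10,14-trimethyl-1-(trimethylsilyl)pentadeca-5,13-dien-1-yn-10-ol | C[Si](C)(C)C#CCC/C=C(\C)CC[C@@H](Br)[C@@](C)(O)CCC=C(C)C
F7 | step 12 | {[(1Z,5E,9R,10S)-9-bromo-10-chloro-1-iodo-6,10,14-trimethylpentadeca-1,5,13-trien-2-yl]methyl}trimethylsilane | I/C=C(\C[Si](C)(C)C)CC/C=C(\C)CC[C@@H](Br)[C@@](C)(Cl)CCC=C(C)C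
F8 | step 12 | {[2-(acetyloxy)-3-bromo-5-(methoxycarbonyl)phenyl]methyl}zinc bromide | COC(=O)c1cc(Br)c(OC(C)=O)c(C[Zn]Br)c1
F9 | step 13 | methyl 4-(acetyloxy)-3-bromo-5-{(2Z)-5-[(1R,2R,3R)-3-bromo-6-chloro-2,6-dimethyl-2-(4-methylpent-3-en-1-yl)cyclohexyl]-3-[(trimethylsilyl)methyl]pent-2-en-1-yl}benzoate (either C6 epimer) | COC(=O)c1cc(Br)c(OC(C)=O)c(C/C=C(\C[Si](C)(C)C)CC[C@@H]2[C@@](C)(CCC=C(C)C)[C@H](Br)CCC2(C)Cl)c1
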